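## Analysis of the target

The target is a plakortide-type peroxy acid. Its core is a 1,2-dioxane (O1–O2–C3–C4–C5–C6) with an acetic acid arm (C1–C2) on C3, a methyl on C4, and both a methyl and the C7–C14 chain on C6. The chain carries a methyl stereocentre at C8 and ends in a (10E,12E)-10,12-dimethyl diene with a benzylic C14 methylene.

There are four stereocentres: C3 (R), C4 (S) and C6 (R) on the ring, and C8 (R) in the chain. In the chair the acetate arm, the C4 methyl and the C7 chain are all equatorial, while H3 and the C6 methyl are axial. The arm is therefore trans to the C4 methyl, and the C4 and C6 methyls are trans. C8 is separated from the ring by C7 and the quaternary C6, so it cannot be relayed from the ring and has to arrive with its own fragment.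

The O–O bond does not tolerate reductants, radicals or low-valent metals at elevated temperature. The β-peroxy acid can open by retro-oxa-Michael reaction in base. The diene and the doubly activated C14 methylene do not tolerate ozone, acid or radical chains.

The hard points are the quaternary peroxy carbon C6 with defined configuration and the timing of the peroxide: the oxidant that makes it would destroy the diene, and what follows must spare it.

The route rests on one structural feature. C3–C4–C5–C6 is a four-carbon unit with one peroxide oxygen on each end, which is a 3-methylcyclobutene whose C3=C6 double bond has been cut and bridged by O–O. Ozonolysis of that cyclobutene gives a bicyclic ozonide that already contains the dioxane. It differs from the target ring only in an ether bridge, which has to become H on C3 and CH3 on C6.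

## Retrosynthetic reasoning

**Acid.** Target 32 is traced to methyl ester 30 by cutting the ester C–O bond. The ester keeps the acid from quenching organometallics and from taking part at the C3 cation. The forward hydrolysis has to be mild enough not to open the β-peroxy ester.

**Diene (C11–C12).** Ester 30 is cut between the two alkenes into alkenyl chloride 25 and alkenyl boronate 29. The diene must be made after every oxidative and Lewis-acidic step, so the bond between two sp2 carbons is the natural last C–C bond. The halide sits on the ring fragment because a halo-alkene is electron-poor and survives ozonolysis. Chlorine was chosen over iodine for two reasons. An iodoalkene cannot be carried on the zinc reagent 18 through a palladium coupling. Installing iodine after that coupling would need a carboalumination next to the ester. The forward coupling must proceed with retention on both partners.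

**C3–H.** Dioxane 25 comes from hemiketal 24 by replacing the C3 hydroxyl with hydrogen. The forward step has to deliver hydride axially, cis to the C4 methyl.

**C6–CH3.** Hemiketal 24 comes from ozonide 22 by cutting the C6–CH3 bond and restoring the ether bridge. C6 is addressed first because it ionises more readily than C3, which is deactivated by the β-ester. So the first nucleophile has to be the methyl and the second the hydride. The forward step has to deliver methyl trans to the C4 methyl.

**Peroxide ring (key).** Ozonide 22 is traced to cyclobutene 19 by removing the three oxygen atoms and rejoining C3 and C6. This is the only disconnection that makes both peroxide C–O bonds and the six-membered ring in one operation from a hydrocarbon alkene. The forward ozonolysis must select the cyclobutene over the chloroalkene and recombine intramolecularly.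

**C6–C7.** Cyclobutene 19 is cut at the sp2–sp3 bond into enol triflate 9 and bromide 17 (as zinc reagent 18). This separates the ring, with its single stereocentre C4, from the chain, with C8. No reaction has to relay stereochemistry between them.

**Ring fragment.** Triflate 9 comes from silyl enol ether 7, and that from keto ester 6 by enolisation toward the substituted α-carbon. Keto ester 6 comes from enol ether 3 and bromo ester 4 by cutting C2–C3. Enol ether 3 comes from the symmetric ketone 1 by desymmetrisation, which defines C4 without making a bond to it.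

**Chain fragment.** Chloroalkene 17 comes from alkyne 15 by cutting the C10–CH3 bond (syn methylmetalation fixes the E geometry). Alkyne 15 comes from 14, and 14 from triflate 11 and alkyne 12 by cutting C9–C10. Triflate 11 comes from the bromo alcohol 10, which supplies C8.

**Boronate.** Boronate 29 comes from iodide 28, and 28 from alkyne 26 by syn hydrometalation, which fixes the second E alkene.

## Alternatives that were turned down

**Alternative 1:** Both methyl stereocentres, C4 and C8, are traced to the pseudo-C2-symmetric C3–C9 diol A1. The key step is a two-directional, zirconium-catalysed asymmetric carboalumination of the symmetric silyloxy diene A2 with a trialkylaluminium, followed by aerobic oxidation of the two C–Al bonds.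
- For it: one catalytic operation sets C4 and C8 from an achiral diene. The pseudo-C2-symmetric product is enriched statistically.
- Against it: the step makes no ring. After it the O–O bond, C3 and the quaternary C6 are still missing. C6 would be reached from a carbinol by oxidation, methyl addition and peroxidation, with no element to control its configuration. A 1,6-diene under zirconium and aluminium can also close a ring by intramolecular carbometalation, and the meso-type diastereomers must be removed.
- Comparison: on the two methyl centres this plan is as strong or stronger, since the chosen route uses a stoichiometric chiral base for C4 and a chiral-pool fragment for C8. The chosen route offers in its place the whole dioxane with both C–O bonds in one step, and a much shorter path after the stereocentres are set.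

**Alternative 2:** The C3–C4 bond is cut. The key step is a 6-exo cyclisation of a C4 radical, generated from the secondary iodide A4 in a tin hydride chain, onto C3 of a β-peroxy acrylimide held by a chiral magnesium Lewis acid. It gives the imide A3.
- For it: one step closes the ring, forms a C–C bond, sets C3 and C4 under catalyst control and delivers the acid oxidation level with the full side chain in place. No late coupling is needed.
- Against it: the O–O bond is present during a radical chain. Stannyl radicals attack peroxide oxygen. The cyclised radical at C2 is β to a peroxide oxygen and can collapse to an epoxide with loss of an alkoxyl radical. The diene in A4 is a radical trap. A4 also needs a configured tertiary hydroperoxide at C6, so the hardest centre is moved, not solved.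
- Comparison: it is stronger in convergency and in setting C3 by a catalyst. The chosen route offers a peroxide made by a polar pericyclic sequence, with no radical on a peroxide-bearing skeleton, and C6 set after ring formation by the ring itself.

**Alternative 3:** The O–C6 bond is cut. The key step is an acid-catalysed 6-exo opening of the trisubstituted C6–C7 epoxide in A6 by the C3 hydroperoxide, with inversion at C6. It gives the C7-hydroxy dioxane A5.
- For it: the step is stereospecific. The C6 configuration comes from the epoxide, which reagent-controlled epoxidation can supply. On C6 this is stronger than the kinetic axial attack used in the chosen route.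
- Against it: a configured secondary hydroperoxide at C3 is needed, and displacement at a branched secondary carbon competes with elimination. A5 carries a C7 hydroxyl that the target lacks. Removing it next to a peroxide is hard: a C7 radical is β to the peroxide and fragments, and the position is neopentyl-like for hydride displacement. C1 is at the alcohol level and needs two oxidations.
- Comparison: the chosen route gives up stereospecific control at C6. In return it has no superfluous oxygen to remove and reaches the ring from an alkene in one step.

Key step: step 10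

Assumption: the (R,R)-amide is taken to give the (S)-enolate of 1 by analogy with 4-substituted cyclohexanones; if the sense is opposite, the (S,S)-amide is used and nothing else changes.

## Route

Ring locants in names follow the numbering used above (O1, O2, C3 to C6).

Step 1
Reactants: 1 3-methylcyclobutan-1-one
Product: 3 trimethyl{[(3S)-3-methylcyclobut-1-en-1-yl]oxy}silane, via lithium enolate 2 (not isolated)
Conditions: (R,R)-bis(1-phenylethyl)amine, n-BuLi, LiCl, THF, −78 °C; TMSCl; add 1, −100 °C
Reagents that add atoms: chlorotrimethylsilane C[Si](C)(C)Cl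
Why: Enantioselective deprotonation of a prochiral 3-substituted cyclobutanone by a C2-symmetric chiral lithium amide with in situ silylation (chiral-base desymmetrisation); the base tells the enantiotopic α-methylenes apart and so defines C4 without a bond being made to it. Any minor enantiomer becomes a diastereomer after step 9, because 17 is enantiopure, and can be removed there.

Step 2
Reactants: 3 trimethyl{[(3S)-3-methylcyclobut-1-en-1-yl]oxy}silane; 4 methyl bromoacetate
Product: 6 methyl 2-[(1R,2S)-2-methyl-4-oxocyclobutyl]acetate, via benzyltrimethylammonium enolate 5 (not isolated)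
Conditions: BnMe3NF (anhydrous, 1.1 equiv), 4 (1.5 equiv), 4 Å MS, THF, −20 °C to rt
Reagents that add atoms: none
Why: Fluoride cleaves the O–Si bond and frees the quaternary ammonium enolate regiospecifically, and the reactive α-bromo ester already present in the flask C-alkylates it at once by SN2 (fluoride-promoted monoalkylation of a silyl enol ether). Fast capture leaves little time for proton exchange with the product, which would return achiral ketone 1 and erode the enantiomeric purity. The electrophile should enter trans to the neighbouring methyl, but this α-centre is erased in step 3.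

Step 3
Reactants: 6 methyl 2-[(1R,2S)-2-methyl-4-oxocyclobutyl]acetate
Product: 7 methyl 2-[(4S)-4-methyl-2-[(trimethylsilyl)oxy]cyclobut-1-en-1-yl]acetate
Conditions: TMSCl, NaI, Et3N, MeCN, rt
Reagents that add atoms: chlorotrimethylsilane C[Si](C)(C)Cl
Why: Silyl enol ether formation under equilibrating conditions (iodotrimethylsilane made in situ, amine base) should favour the more substituted, tetrasubstituted enol ether toward the acetate-bearing carbon. C4 is β to the carbonyl and is not affected.

Step 4
Reactants: 7 methyl 2-[(4S)-4-methyl-2-[(trimethylsilyl)oxy]cyclobut-1-en-1-yl]acetate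
Product: 9 methyl 2-[(4S)-4-methyl-2-{[(trifluoromethyl)sulfonyl]oxy}cyclobut-1-en-1-yl]acetate, via caesium enolate 8 (not isolated)
Conditions: CsF, PhNTf2, DME, rt
Reagents that add atoms: N-phenylbis(trifluoromethanesulfonimide) O=S(=O)(N(c1ccccc1)S(=O)(=O)C(F)(F)F)C(F)(F)F
Why: Fluoride cleaves the O–Si bond and the enolate is O-sulfonylated at once (enol triflate formation from a silyl enol ether). The double-bond position fixed in 7 is kept, and no strong base comes near the ester.

Step 5
Reactants: 10 (2R)-3-bromo-2-methylpropan-1-ol
Product: 11 (2R)-3-bromo-2-methylpropyl trifluoromethanesulfonate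
Conditions: Tf2O, 2,6-lutidine, CH2Cl2, −78 °C; used without purification
Reagents that add atoms: trifluoromethanesulfonic anhydride O=S(=O)(OS(=O)(=O)C(F)(F)F)C(F)(F)F
Why: O-Sulfonylation of a primary alcohol. The triflate is far more reactive than the primary bromide at the other end, which tells the two termini apart.

Step 6
Reactants: 11 (2R)-3-bromo-2-methylpropyl trifluoromethanesulfonate; 12 ethynyltrimethylsilane
Product: 14 [(4R)-5-bromo-4-methylpent-1-yn-1-yl]trimethylsilane, via lithium (trimethylsilyl)acetylide 13 (not isolated)
Conditions: 12, n-BuLi, THF, −78 °C; then 11, DMPU, −78 to −20 °C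
Reagents that add atoms: none
Why: SN2 alkynylation of a primary triflate by a lithium acetylide forms C9–C10. The bromide does not react at this temperature and the stereocentre is not involved.

Step 7
Reactants: 14 [(4R)-5-bromo-4-methylpent-1-yn-1-yl]trimethylsilane
Product: 15 (4R)-5-bromo-4-methylpent-1-yne
Conditions: K2CO3 (cat.), MeOH, 0 °C to rt
Reagents that add atoms: none
Why: Base-catalysed methanolysis of the alkynyl C–Si bond (protodesilylation); the hindered primary bromide should survive the short exposure.

Step 8
Reactants: 15 (4R)-5-bromo-4-methylpent-1-yne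
Product: 17 (1E,4R)-5-bromo-1-chloro-2,4-dimethylpent-1-ene, via alkenylalane 16 (not isolated)
Conditions: Me3Al, Cp2ZrCl2 (20 mol%), CH2Cl2, 0 °C to rt; then NCS, THF, −30 to 0 °C
Reagents that add atoms: trimethylaluminium C[Al](C)C; N-chlorosuccinimide O=C1CCC(=O)N1Cl
Why: Negishi zirconium-catalysed methylalumination of a terminal alkyne adds methyl and aluminium syn, methyl to the internal carbon. Chlorinolysis of the C–Al bond with retention gives the E-chloroalkene.

Step 9
Reactants: 17 (1E,4R)-5-bromo-1-chloro-2,4-dimethylpent-1-ene; 9 methyl 2-[(4S)-4-methyl-2-{[(trifluoromethyl)sulfonyl]oxy}cyclobut-1-en-1-yl]acetate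
Product: 19 methyl 2-[(4S)-2-[(2S,4E)-5-chloro-2,4-dimethylpent-4-en-1-yl]-4-methylcyclobut-1-en-1-yl]acetate, via alkylzinc bromide 18 (not isolated)
Conditions: 17, Zn dust, I2 (5 mol%), DMA, 80 °C; then 9, Pd(dppf)Cl2 (5 mol%), THF, 50 °C
Reagents that add atoms: none
Why: Zinc inserts into the primary C–Br bond, and Negishi sp3–sp2 coupling with the enol triflate forms C6–C7. The chelating diphosphine suppresses β-hydride elimination and leaves the alkenyl C–Cl bond alone; no stereocentre is touched.

Step 10
Reactants: 19 methyl 2-[(4S)-2-[(2S,4E)-5-chloro-2,4-dimethylpent-4-en-1-yl]-4-methylcyclobut-1-en-1-yl]acetate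
Product: 22 methyl 2-[(1R,4S,5S)-1-[(2R,4E)-5-chloro-2,4-dimethylpent-4-en-1-yl]-5-methyl-2,3,7-trioxabicyclo[2.2.1]heptan-4-yl]acetate, via primary ozonide 20 (not isolated), via keto carbonyl oxide 21 (not isolated)
Conditions: O3 (1.0 equiv, titrated solution in CH2Cl2), CH2Cl2, −78 °C; N2 purge; no reductive work-up
Reagents that add atoms: ozone [O-][O+]=O
Why: Ozone adds to the strained tetrasubstituted C3=C6 bond by a concerted 1,3-dipolar cycloaddition to give the 1,2,3-trioxolane 20, which cycloreverts to a ketone and a carbonyl oxide that stay joined through C4–C5 (21 and its regioisomer with C3 and C6 exchanged). The carbonyl oxide then adds across the tethered ketone in a second, intramolecular 1,3-dipolar cycloaddition, which forms the O–C3 and O–C6 peroxide bonds and the ether bridge; both regioisomeric pairs close to the same constitution. The closest known reaction is the ozonolysis of 1,2-dialkylcyclobutenes and 1,2-dialkylcyclopentenes in non-participating solvents, which gives isolable bicyclic ozonides by this Criegee sequence. The 1,2,4-trioxolane closes by cycloaddition, not by a nucleophilic exo or endo closure, and with it the six-membered 1,2-dioxane ring C3–C4–C5–C6–O–O and the five-membered oxolane ring C3–C4–C5–C6–O of the bicyclo[2.2.1] skeleton arise together. No lasting stereocentre is created: the bridgeheads are cis by necessity, and the two diastereomers with the C4 methyl endo or exo to the ether bridge are both carried on, because C3 and C6 are ionised in steps 11 and 12; C4 and C8 are not touched. The step needs chemoselectivity for the cyclobutene over the chloroalkene, which rests on release of four-ring strain and on four alkyl donors against an alkene deactivated by chlorine, with ozone limited to one equivalent. It also needs recombination to win over oligomerisation, solvent capture or tautomerisation of the carbonyl oxide, which the two-carbon tether, the low temperature and the non-nucleophilic solvent should secure.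

Step 11
Reactants: 22 methyl 2-[(1R,4S,5S)-1-[(2R,4E)-5-chloro-2,4-dimethylpent-4-en-1-yl]-5-methyl-2,3,7-trioxabicyclo[2.2.1]heptan-4-yl]acetate
Product: 24 methyl 2-[(3R,4S,6R)-6-[(2R,4E)-5-chloro-2,4-dimethylpent-4-en-1-yl]-3-hydroxy-4,6-dimethyl-1,2-dioxan-3-yl]acetate, via silyl peroxyketal 23 (not isolated)
Conditions: Me3Al (3 equiv), TMSOTf (1.2 equiv), CH2Cl2, −78 °C; aq. potassium sodium tartrate, then brief aq. citric acid
Reagents that add atoms: trimethylaluminium C[Al](C)C
Why: Proposed new method: TMSOTf should silylate the ether-bridge oxygen, the most basic of the three, and the C6–O bond should ionise to a six-membered peroxycarbenium ion, because C6 carries two alkyl donors while C3 is deactivated by the β-ester. Me3Al should then transfer methyl along the axial trajectory of the half-chair that keeps the C4 methyl pseudo-equatorial, that is trans to the C4 methyl, so both bridgehead diastereomers of 22 converge on the 6R centre in 23, and work-up cleaves the O–Si bond. The closest known reactions are Lewis-acid substitutions of ozonides and of 3-alkoxy-1,2-dioxolanes and -dioxanes by allylsilanes and silyl enol ethers through peroxycarbenium ions, and the Me3Al/TMSOTf methylation of cyclic oxocarbenium ions derived from lactol derivatives.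

Step 12
Reactants: 24 methyl 2-[(3R,4S,6R)-6-[(2R,4E)-5-chloro-2,4-dimethylpent-4-en-1-yl]-3-hydroxy-4,6-dimethyl-1,2-dioxan-3-yl]acetate
Product: 25 methyl 2-[(3R,4S,6R)-6-[(2R,4E)-5-chloro-2,4-dimethylpent-4-en-1-yl]-4,6-dimethyl-1,2-dioxan-3-yl]acetate
Conditions: Et3SiH (5 equiv), TMSOTf (1.1 equiv), CH2Cl2, −78 to −40 °C
Reagents that add atoms: none
Why: Ionic hydrogenation of a cyclic hemiketal: loss of the C3 oxygen substituent gives the 1,2-dioxan-3-ylium ion and the silane delivers hydride. The quaternary C6 locks the half-chair with the C4 methyl and the C7 chain pseudo-equatorial, and axial attack, cis to the C4 methyl, should place the acetate arm equatorial and trans to that methyl (3R).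

Step 13
Reactants: 26 (but-2-yn-1-yl)benzene
Product: 28 [(2E)-3-iodobut-2-en-1-yl]benzene, via alkenylzirconocene chloride 27 (not isolated)
Conditions: Cp2Zr(H)Cl (1.3 equiv), THF, rt to 40 °C; then I2, 0 °C
Reagents that add atoms: iodine II
Why: Hydrozirconation adds Zr–H syn, and with a slight excess of reagent the regioisomers equilibrate so that zirconium sits on the less hindered, methyl-bearing carbon. Iodinolysis with retention gives the E-iodide, and the minor regioisomer is removed here.

Step 14
Reactants: 28 [(2E)-3-iodobut-2-en-1-yl]benzene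
Product: 29 4,4,5,5-tetramethyl-2-[(2Z)-4-phenylbut-2-en-2-yl]-1,3,2-dioxaborolane
Conditions: B2pin2, PdCl2(PPh3)2 (3 mol%), PPh3, KOPh, toluene, 50 °C
Reagents that add atoms: bis(pinacolato)diboron CC1(C)OB(OC1(C)C)B1OC(C)(C)C(C)(C)O1
Why: Miyaura borylation of an alkenyl iodide, with retention of the alkene geometry. The descriptor changes to Z only because boron ranks below carbon.

Step 15
Reactants: 25 methyl 2-[(3R,4S,6R)-6-[(2R,4E)-5-chloro-2,4-dimethylpent-4-en-1-yl]-4,6-dimethyl-1,2-dioxan-3-yl]acetate; 29 4,4,5,5-tetramethyl-2-[(2Z)-4-phenylbut-2-en-2-yl]-1,3,2-dioxaborolane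
Product: 30 methyl 2-[(3R,4S,6R)-4,6-dimethyl-6-[(2R,4E,6E)-2,4,6-trimethyl-8-phenylocta-4,6-dien-1-yl]-1,2-dioxan-3-yl]acetate
Conditions: Pd(OAc)2 (5 mol%), SPhos (10 mol%), K3PO4, THF/H2O, rt to 40 °C
Reagents that add atoms: none
Why: Suzuki–Miyaura coupling of an unactivated alkenyl chloride, which a dialkylbiarylphosphine ligand makes possible near room temperature. Both partners couple with retention, so the 4E,6E diene results, and a saturated dialkyl peroxide should not be attacked by the zerovalent palladium catalyst under these conditions.

Step 16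
Reactants: 30 methyl 2-[(3R,4S,6R)-4,6-dimethyl-6-[(2R,4E,6E)-2,4,6-trimethyl-8-phenylocta-4,6-dien-1-yl]-1,2-dioxan-3-yl]acetate
Product: 32 2-[(3R,4S,6R)-4,6-dimethyl-6-[(2R,4E,6E)-2,4,6-trimethyl-8-phenylocta-4,6-dien-1-yl]-1,2-dioxan-3-yl]acetic acid, via lithium carboxylate 31 (not isolated)
Conditions: LiOH, THF/MeOH/H2O, 0 °C to rt; then 1 M HCl to pH 3
Reagents that add atoms: lithium hydroxide [Li+].[OH-]
Why: Saponification of a methyl ester by acyl–oxygen cleavage. Cold hydroxide should leave the O–O bond and the C3 centre intact.

## Compound list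

1 | 3-methylcyclobutan-1-one | CC1CC(=O)C1 | starting material
2 | lithium (3S)-3-methylcyclobut-1-en-1-olate | [Li+].[O-]C1=C[C@@H](C)C1 | intermediate
3 | trimethyl{[(3S)-3-methylcyclobut-1-en-1-yl]oxy}silane | C[Si](C)(C)OC1=C[C@@H](C)C1 | intermediate
4 | methyl bromoacetate | BrCC(=O)OC | starting material
5 | benzyltrimethylammonium (3S)-3-methylcyclobut-1-en-1-olate | C[N+](C)(C)Cc1ccccc1.[O-]C1=C[C@@H](C)C1 | intermediate
6 | methyl 2-[(1R,2S)-2-methyl-4-oxocyclobutyl]acetate | O=C1C[C@H](C)[C@H]1CC(=O)OC | intermediate
7 | methyl 2-[(4S)-4-methyl-2-[(trimethylsilyl)oxy]cyclobut-1-en-1-yl]acetate | C[Si](C)(C)OC1=C(CC(=O)OC)[C@@H](C)C1 | intermediate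
8 | caesium (3S)-2-(2-methoxy-2-oxoethyl)-3-methylcyclobut-1-en-1-olate | [Cs+].[O-]C1=C(CC(=O)OC)[C@@H](C)C1 | intermediate
9 | methyl 2-[(4S)-4-methyl-2-{[(trifluoromethyl)sulfonyl]oxy}cyclobut-1-en-1-yl]acetate | O=S(=O)(OC1=C(CC(=O)OC)[C@@H](C)C1)C(F)(F)F | intermediate
10 | (2R)-3-bromo-2-methylpropan-1-ol | OC[C@@H](C)CBr | starting material
11 | (2R)-3-bromo-2-methylpropyl trifluoromethanesulfonate | O=S(=O)(OC[C@@H](C)CBr)C(F)(F)F | intermediate
12 | ethynyltrimethylsilane | C#C[Si](C)(C)C | starting material
13 | lithium (trimethylsilyl)acetylide | [Li+].[C-]#C[Si](C)(C)C | intermediate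
14 | [(4R)-5-bromo-4-methylpent-1-yn-1-yl]trimethylsilane | C[Si](C)(C)C#CC[C@@H](C)CBr | intermediate
15 | (4R)-5-bromo-4-methylpent-1-yne | C#CC[C@@H](C)CBr | intermediate
16 | [(1E,4R)-5-bromo-2,4-dimethylpent-1-en-1-yl]dimethylalumane | C[Al](C)/C=C(\C)C[C@@H](C)CBr | intermediate
17 | (1E,4R)-5-bromo-1-chloro-2,4-dimethylpent-1-ene | Cl/C=C(\C)C[C@@H](C)CBr | intermediate
18 | bromo[(2R,4E)-5-chloro-2,4-dimethylpent-4-en-1-yl]zinc | Cl/C=C(\C)C[C@@H](C)C[Zn]Br | intermediate
19 | methyl 2-[(4S)-2-[(2S,4E)-5-chloro-2,4-dimethylpent-4-en-1-yl]-4-methylcyclobut-1-en-1-yl]acetate | Cl/C=C(\C)C[C@@H](C)CC1=C(CC(=O)OC)[C@@H](C)C1 | intermediate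
20 | methyl 2-[(6S)-1-[(2R,4E)-5-chloro-2,4-dimethylpent-4-en-1-yl]-6-methyl-2,3,4-trioxabicyclo[3.2.0]heptan-5-yl]acetate (primary ozonide, both faces) | Cl/C=C(\C)C[C@@H](C)CC12OOOC1(CC(=O)OC)[C@@H](C)C2 | intermediate
21 | C6 carbonyl oxide of methyl (4S,8R,10E)-11-chloro-4,8,10-trimethyl-3,6-dioxoundec-10-enoate (keto carbonyl oxide; the C3 carbonyl oxide forms alongside) | Cl/C=C(\C)C[C@@H](C)CC(=[O+][O-])C[C@H](C)C(=O)CC(=O)OC | intermediate
22 | methyl 2-[(1R,4S,5S)-1-[(2R,4E)-5-chloro-2,4-dimethylpent-4-en-1-yl]-5-methyl-2,3,7-trioxabicyclo[2.2.1]heptan-4-yl]acetate (5-endo-methyl isomer drawn; the (1S,4R,5S) exo isomer is carried along) | Cl/C=C(\C)C[C@@H](C)C[C@]12C[C@H](C)[C@](CC(=O)OC)(OO1)O2 | intermediate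
23 | methyl 2-[(3R,4S,6R)-6-[(2R,4E)-5-chloro-2,4-dimethylpent-4-en-1-yl]-4,6-dimethyl-3-[(trimethylsilyl)oxy]-1,2-dioxan-3-yl]acetate (from the drawn isomer of 22; the C3 epimer arises from the other) | Cl/C=C(\C)C[C@@H](C)C[C@]1(C)C[C@H](C)[C@](O[Si](C)(C)C)(CC(=O)OC)OO1 | intermediate
24 | methyl 2-[(3R,4S,6R)-6-[(2R,4E)-5-chloro-2,4-dimethylpent-4-en-1-yl]-3-hydroxy-4,6-dimethyl-1,2-dioxan-3-yl]acetate (axial-hydroxyl anomer drawn; anomers interconvert) | Cl/C=C(\C)C[C@@H](C)C[C@]1(C)C[C@H](C)[C@@](O)(CC(=O)OC)OO1 | intermediate
25 | methyl 2-[(3R,4S,6R)-6-[(2R,4E)-5-chloro-2,4-dimethylpent-4-en-1-yl]-4,6-dimethyl-1,2-dioxan-3-yl]acetate | Cl/C=C(\C)C[C@@H](C)C[C@]1(C)C[C@H](C)[C@@H](CC(=O)OC)OO1 | intermediate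
26 | (but-2-yn-1-yl)benzene | CC#CCc1ccccc1 | starting material
27 | chlorobis(cyclopentadienyl)[(2E)-4-phenylbut-2-en-2-yl]zirconium | C/C(=C\Cc1ccccc1)[Zr](Cl)(C1C=CC=C1)C1C=CC=C1 | intermediate
28 | [(2E)-3-iodobut-2-en-1-yl]benzene | C/C(I)=C\Cc1ccccc1 | intermediate
29 | 4,4,5,5-tetramethyl-2-[(2Z)-4-phenylbut-2-en-2-yl]-1,3,2-dioxaborolane | C/C(=C\Cc1ccccc1)B1OC(C)(C)C(C)(C)O1 | intermediate
30 | methyl 2-[(3R,4S,6R)-4,6-dimethyl-6-[(2R,4E,6E)-2,4,6-trimethyl-8-phenylocta-4,6-dien-1-yl]-1,2-dioxan-3-yl]acetate | CC(=C\Cc1ccccc1)/C=C(\C)C[C@@H](C)C[C@]1(C)C[C@H](C)[C@@H](CC(=O)OC)OO1 | intermediate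
31 | lithium 2-[(3R,4S,6R)-4,6-dimethyl-6-[(2R,4E,6E)-2,4,6-trimethyl-8-phenylocta-4,6-dien-1-yl]-1,2-dioxan-3-yl]acetate | CC(=C\Cc1ccccc1)/C=C(\C)C[C@@H](C)C[C@]1(C)C[C@H](C)[C@@H](CC(=O)[O-])OO1.[Li+] | intermediate
32 | 2-[(3R,4S,6R)-4,6-dimethyl-6-[(2R,4E,6E)-2,4,6-trimethyl-8-phenylocta-4,6-dien-1-yl]-1,2-dioxan-3-yl]acetic acid | CC(=C\Cc1ccccc1)/C=C(\C)C[C@@H](C)C[C@]1(C)C[C@H](C)[C@@H](CC(=O)O)OO1 | target

## Step count and least certain steps

Total: 16 steps. The longest linear sequence is 10 steps (steps 1–4, 9–12, 15, 16 from ketone 1). The chain branch (steps 5–8, then 9–12, 15, 16) is equally long.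

**Step 11 (proposed new method).** The likely failures are O–O heterolysis with alkyl migration under the silyl triflate, methyl transfer to a peroxide oxygen instead of carbon, or collapse of the C3 silyl ketal to an acyclic intermediate, which would erode facial control at C6. The fallback uses known chemistry, sets out from 22 and comes back at 24. PPh3 reduces the ozonide to the diketo ester F1. Ph3P=CH2 in excess, with the β-keto ester protected as its enolate, methylenates the C6 ketone to the methylidene keto ester F2. Cobalt-catalysed hydroperoxysilylation (Co(thd)2, O2, Et3SiH) adds the peroxide at the tertiary carbon to give the silyl peroxide F3; it is not stereoselective, so the C6 epimers have to be separated. Bu4NF/AcOH frees the hydroperoxide F4, which closes onto the C3 ketone to 24.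

**Step 10 (key step).** Ozone may attack the chloroalkene once or while the cyclobutene is consumed. The carbonyl oxide next to the ester-activated methylene may also tautomerise or oligomerise before it is captured. The fallback sets out from 19 and comes back at 22. Dimethyldioxirane epoxidises only the electron-rich cyclobutene, to the epoxide F5. H5IO6 in aqueous THF cleaves it to the diketo ester F1 described above. Ethereal H2O2 with BF3·OEt2 or P2O5 condenses the 1,4-diketone to the same bicyclic peroxide 22.

**Step 12.** The hemiketal may ionise by ring opening, losing the peroxide oxygen instead of the hydroxyl, so that the acyclic ketone is reduced; elimination toward C2 and poor facial selectivity are further risks. The fallback sets out from 24 and comes back at 25. Methanol and camphorsulfonic acid give the methyl peroxyketal F6, which cannot open to a ketone. TiCl4 and Et3SiH at −78 °C then substitute methoxide by hydride on this locked 3-alkoxy-1,2-dioxane.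

**Step 3.** Enolisation may be incompletely regioselective, with competing enolisation toward the ring methylene C5 giving the isomeric enol ether and triflate. The fallback sets out from 3 and comes back at 9. A Mukaiyama aldol reaction with methyl glyoxylate (BF3·OEt2) gives the aldol F7. MsCl and Et3N give the alkylidene ketone F8. LiBH(s-Bu)3 adds hydride to the exocyclic β-carbon to give the regiospecific lithium enolate F9, which is trapped with PhNTf2 as 9.

**Step 15.** Oxidative addition of the C–Cl bond may be slow and force temperatures at which aqueous base opens the β-peroxy ester or the electron-rich catalyst attacks the O–O bond. The fallback sets out from 26 (through 27) and 25, and comes back at 30. ZnCl2 converts 27 into the alkenylzinc chloride F10. A base-free Negishi coupling with 25 (Pd(P(t-Bu)3)2, THF/NMP, rt to 50 °C) then forms the diene.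

## Further compounds

F1 | step 11 | methyl (4S,8R,10E)-11-chloro-4,8,10-trimethyl-3,6-dioxoundec-10-enoate | Cl/C=C(\C)C[C@@H](C)CC(=O)C[C@H](C)C(=O)CC(=O)OC
F2 | step 11 | methyl (4S,8S,10E)-11-chloro-4,8,10-trimethyl-6-methylidene-3-oxoundec-10-enoate | Cl/C=C(\C)C[C@@H](C)CC(=C)C[C@H](C)C(=O)CC(=O)OC
F3 | step 11 | methyl (4S,6R,8R,10E)-11-chloro-4,6,8,10-tetramethyl-3-oxo-6-[(triethylsilyl)peroxy]undec-10-enoate | Cl/C=C(\C)C[C@@H](C)C[C@@](C)(OO[Si](CC)(CC)CC)C[C@H](C)C(=O)CC(=O)OC
F4 | step 11 | methyl (4S,6R,8R,10E)-11-chloro-6-hydroperoxy-4,6,8,10-tetramethyl-3-oxoundec-10-enoate | Cl/C=C(\C)C[C@@H](C)C[C@@](C)(OO)C[C@H](C)C(=O)CC(=O)OC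
F5 | step 10 | methyl 2-[(2S)-4-[(2R,4E)-5-chloro-2,4-dimethylpent-4-en-1-yl]-2-methyl-5-oxabicyclo[2.1.0]pentan-1-yl]acetate (both epoxide faces) | Cl/C=C(\C)C[C@@H](C)CC12OC1(CC(=O)OC)[C@@H](C)C2
F6 | step 12 | methyl 2-[(3R,4S,6R)-6-[(2R,4E)-5-chloro-2,4-dimethylpent-4-en-1-yl]-3-methoxy-4,6-dimethyl-1,2-dioxan-3-yl]acetate | Cl/C=C(\C)C[C@@H](C)C[C@]1(C)C[C@H](C)[C@@](OC)(CC(=O)OC)OO1
F7 | step 3 | methyl 2-hydroxy-2-[(1S,2S)-2-methyl-4-oxocyclobutyl]acetate (carbinol epimers) | O=C1C[C@H](C)[C@H]1C(O)C(=O)OC
F8 | step 3 | methyl 2-[(2S)-2-methyl-4-oxocyclobutylidene]acetate (alkene geometry immaterial) | O=C1C[C@H](C)C1=CC(=O)OC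
F9 | step 3 | lithium (3S)-2-(2-methoxy-2-oxoethyl)-3-methylcyclobut-1-en-1-olate | [Li+].[O-]C1=C(CC(=O)OC)[C@@H](C)C1
F10 | step 15 | chloro[(2E)-4-phenylbut-2-en-2-yl]zinc | C/C(=C\Cc1ccccc1)[Zn]Cl
A1 | alternative 1 | (2S,6S)-4-[(tert-butyldimethylsilyl)oxy]-2,6-dimethylheptane-1,7-diol | OC[C@@H](C)CC(O[Si](C)(C)C(C)(C)C)C[C@H](C)CO
A2 | alternative 1 | tert-butyl(hepta-1,6-dien-4-yloxy)dimethylsilane | C=CCC(O[Si](C)(C)C(C)(C)C)CC=C
A3 | alternative 2 | 3-{2-[(3R,4S,6R)-4,6-dimethyl-6-[(2R,4E,6E)-2,4,6-trimethyl-8-phenylocta-4,6-dien-1-yl]-1,2-dioxan-3-yl]acetyl}-1,3-oxazolidin-2-one | CC(=C\Cc1ccccc1)/C=C(\C)C[C@@H](C)C[C@]1(C)C[C@H](C)[C@@H](CC(=O)N2CCOC2=O)OO1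
A4 | alternative 2 | 3-[(2E)-3-{[(4R,6R,8E,10E)-2-iodo-4,6,8,10-tetramethyl-12-phenyldodeca-8,10-dien-4-yl]peroxy}prop-2-enoyl]-1,3-oxazolidin-2-one | CC(=C\Cc1ccccc1)/C=C(\C)C[C@@H](C)C[C@](C)(CC(C)I)OO/C=C/C(=O)N1CCOC1=O
A5 | alternative 3 | (1R,2R,4E)-1-[(3R,4S,6S)-3-{2-[(tert-butyldimethylsilyl)oxy]ethyl}-4,6-dimethyl-1,2-dioxan-6-yl]-5-iodo-2,4-dimethylpent-4-en-1-ol | I/C=C(\C)C[C@@H](C)[C@@H](O)[C@]1(C)C[C@H](C)[C@@H](CCO[Si](C)(C)C(C)(C)C)OO1
A6 | alternative 3 | tert-butyl{[(3R,4S)-3-hydroperoxy-5-[(2R,3R)-3-[(2R,4E)-5-iodo-4-methylpent-4-en-2-yl]-2-methyloxiran-2-yl]-4-methylpentyl]oxy}dimethylsilane | I/C=C(\C)C[C@@H](C)[C@H]1O[C@]1(C)C[C@H](C)[C@@H](CCO[Si](C)(C)C(C)(C)C)OO
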